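**Plan**
- Retrosynthetic cuts, in order: the C6–O acyl bond of the hydroxytiglate, the ring bond C5–C6 (carbonyl-ene), the C1–C2 bond (vinylchromium addition to a two-carbon aldehyde) and the C3–C4 bond (alkynylation of 3-methylbut-2-enal).
- Forward: C3–C4 is joined first, the alkyne becomes a Z-vinyl iodide, C4 is acylated, the C1/C6 unit is added and oxidised to a Z-vinylglyoxal. The only ring closes in step 8 through C5–C6, followed by hydrogenation, esterification at O6 and desilylation.
- Enabling feature (ring numbered C1 ketone, C2 hydroxymethyl carbon, C3, C4 isobutyrate carbon, C5 isopropyl carbon, C6 hydroxytiglate carbon): an oxygenated C6 lying between the C1 carbonyl and a C5 that carries a three-carbon branch is what an ene reaction of an α-keto aldehyde with a prenyl-type alkene leaves behind, and the C2=C3 double bond holds the two partners cis.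
- Stereochemistry: C4 comes from a catalytic enantioselective alkynylation. C5 and C6 arise together in the ene closure, 5,6-trans from the chelated chair-like transition state, with their sense relative to C4 enforced by a chiral divalent-copper Lewis acid. The Z-alkene comes from trans-hydroalumination and the E-enoate from a stabilised Wittig reaction.

Key step: step 8

Assumption: the facial sense of the two chiral catalysts is taken from their closest analogies ((S,S)-ProPhenol adding the alkynylzinc to the Si face of the enal, the (R,R)-t-Bu-box copper complex leaving the Re face of the chelated aldehyde open); should either prove reversed, the antipodal ligand is used.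

**Step 1**
Reactants: 1 prop-2-yn-1-ol
Product: 2 tert-butyl(diphenyl)(prop-2-yn-1-yloxy)silane
Conditions: TBDPSCl, imidazole, DMF, 0 °C → rt
Reagents that add atoms: tert-butyl(chloro)diphenylsilane, CC(C)(C)[Si](Cl)(c1ccccc1)c1ccccc1
Why: Imidazole-promoted silylation of a primary alcohol (silyl ether formation) installs a tert-butyldiphenylsilyl group that will outlast the later acid-mediated removal of a primary tert-butyldimethylsilyl ether.

**Step 2**
Reactants: 2 tert-butyl(diphenyl)(prop-2-yn-1-yloxy)silane, 3 3-methylbut-2-enal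
Product: 5 (4R)-1-[(tert-butyldiphenylsilyl)oxy]-6-methylhept-5-en-2-yn-4-ol, via alkynyl(methyl)zinc 4 (not isolated)
Conditions: 2 (excess), Me2Zn, (S,S)-ProPhenol (10 mol%), Ph3P=O (20 mol%), toluene, 0 °C; then 3, 0–4 °C
Reagents that add atoms: none
Why: Zinc–ProPhenol-catalysed enantioselective alkynylation of an α,β-unsaturated aldehyde: Me2Zn converts 2 into the alkynylzinc 4, the dinuclear zinc–ligand complex binds the aldehyde and delivers the alkynyl group to its Si face, and this catalyst control sets the carbinol centre as 4R, the future C4 of the ring.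

**Step 3**
Reactants: 5 (4R)-1-[(tert-butyldiphenylsilyl)oxy]-6-methylhept-5-en-2-yn-4-ol
Product: 7 (2Z,4R)-1-[(tert-butyldiphenylsilyl)oxy]-2-iodo-6-methylhepta-2,5-dien-4-ol, via cyclic vinylalanate 6 (not isolated)
Conditions: NaAlH2(OCH2CH2OMe)2, THF, 0 °C; then I2, THF, −78 → 0 °C
Reagents that add atoms: iodine, [I][I]
Why: Hydroxyl-directed trans-hydroalumination of a propargylic alcohol followed by iodinolysis: the aluminium alkoxide delivers hydride to the proximal alkyne carbon to give the five-membered alanate 6, and iodine replaces aluminium with retention, so that iodine sits on the carbon bearing CH2OSi and cis to C4 (Z) while the carbinol centre is untouched.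

**Step 4**
Reactants: 7 (2Z,4R)-1-[(tert-butyldiphenylsilyl)oxy]-2-iodo-6-methylhepta-2,5-dien-4-ol, 8 2-methylpropanoyl chloride
Product: 9 (2Z,4R)-1-[(tert-butyldiphenylsilyl)oxy]-2-iodo-6-methylhepta-2,5-dien-4-yl 2-methylpropanoate
Conditions: pyridine, DMAP (5 mol%), CH2Cl2, 0 °C
Reagents that add atoms: none
Why: DMAP-catalysed acylation of a secondary alcohol with an acid chloride takes place at oxygen with retention at C4 and puts the isobutyrate in place while this is the only free hydroxyl.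

**Step 5**
Reactants: 9 (2Z,4R)-1-[(tert-butyldiphenylsilyl)oxy]-2-iodo-6-methylhepta-2,5-dien-4-yl 2-methylpropanoate, 10 [(tert-butyldimethylsilyl)oxy]acetaldehyde
Product: 11 (3Z,5R)-1-[(tert-butyldimethylsilyl)oxy]-3-{[(tert-butyldiphenylsilyl)oxy]methyl}-2-hydroxy-7-methylocta-3,6-dien-5-yl 2-methylpropanoate (both C2 epimers)
Conditions: CrCl2 (4 equiv), NiCl2 (2 mol%), DMSO, rt
Reagents that add atoms: none
Why: Nozaki–Hiyama–Kishi coupling, in which zerovalent nickel inserts into the C–I bond and the derived vinylchromium species adds to the aldehyde with retention of alkene geometry and tolerance of the ester and silyl ethers; the new carbinol centre forms as a mixture of epimers that is erased in step 7.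

**Step 6**
Reactants: 11 (3Z,5R)-1-[(tert-butyldimethylsilyl)oxy]-3-{[(tert-butyldiphenylsilyl)oxy]methyl}-2-hydroxy-7-methylocta-3,6-dien-5-yl 2-methylpropanoate
Product: 12 (3Z,5R)-3-{[(tert-butyldiphenylsilyl)oxy]methyl}-1,2-dihydroxy-7-methylocta-3,6-dien-5-yl 2-methylpropanoate (both C2 epimers)
Conditions: PPTS (10 mol%), MeOH, 0 °C → rt
Reagents that add atoms: none
Why: Acid-catalysed methanolysis of silyl ethers cleaves the primary tert-butyldimethylsilyl ether far faster than the tert-butyldiphenylsilyl ether and does not touch the ester, so only the 1,2-diol is unveiled.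

**Step 7**
Reactants: 12 (3Z,5R)-3-{[(tert-butyldiphenylsilyl)oxy]methyl}-1,2-dihydroxy-7-methylocta-3,6-dien-5-yl 2-methylpropanoate
Product: 13 (3Z,5R)-3-{[(tert-butyldiphenylsilyl)oxy]methyl}-7-methyl-1,2-dioxoocta-3,6-dien-5-yl 2-methylpropanoate
Conditions: (COCl)2, DMSO, CH2Cl2, −78 °C; Et3N, −78 → −20 °C; short silica filtration, used at once
Reagents that add atoms: none
Why: Swern oxidation turns the secondary allylic and the primary carbinol into ketone and aldehyde without C–C cleavage of the 1,2-diol, under cold base-quenched conditions that spare the doubly allylic ester and the Z-alkene, and it removes the carbinol epimers.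

**Step 8**
Reactants: 13 (3Z,5R)-3-{[(tert-butyldiphenylsilyl)oxy]methyl}-7-methyl-1,2-dioxoocta-3,6-dien-5-yl 2-methylpropanoate
Product: 14 (4S,5R,6R)-2-{[(tert-butyldiphenylsilyl)oxy]methyl}-6-hydroxy-4-[(2-methylpropanoyl)oxy]-5-(prop-1-en-2-yl)cyclohex-2-en-1-one (4,5-cis and 5,6-trans)
Conditions: [Cu((R,R)-t-Bu-box)](SbF6)2 (10 mol%; t-Bu-box = 2,2'-(propane-2,2-diyl)bis(4-tert-butyl-4,5-dihydrooxazole)), 4 Å molecular sieves, CH2Cl2, 0 °C → rt
Reagents that add atoms: none
Why: The divalent-copper bis(oxazoline) complex chelates the ketone and aldehyde oxygens, and C5 of the trisubstituted alkene attacks the aldehyde carbon while a hydrogen of an allylic methyl passes to the aldehyde oxygen in a chair-like six-centre transition state, a type 1 intramolecular carbonyl-ene reaction (closest precedents: citronellal to isopulegol, bis(oxazoline)copper glyoxylate-ene reactions and intramolecular ene reactions of unsaturated α-keto esters). The six-membered ring closes in the exo sense, the proximal alkene carbon C5 becoming a ring atom through the new C5–C6 bond and the distal carbon staying outside as the isopropenyl group. C6 is set by the chelate, which keeps the aldehyde oxygen pseudo-equatorial, and by the cis-methyl of the prenyl unit, whose allylic 1,3-strain keeps ring carbon C3 out of the inside position and so places the forming isopropenyl group pseudo-equatorial, giving 5,6-trans. C5 relative to C4 requires the acyloxy group in the inside (pseudo-axial) position, which is favoured electronically (a C–O bond anti to the forming bond would drain the attacked alkene) but opposed by 1,3-strain with the same cis-methyl, so the choice is handed to the catalyst, whose (R,R) ligand shields the Si face of the aldehyde and admits C5 only on the Re face, the one that leads to 6R and hence 4,5-cis. Chemoselectivity rests on the aldehyde being far more electrophilic than the ketone (which could only give a five-membered ring), on the Z-alkene holding C5 and C6 within bonding distance, and on a mild aprotic Lewis acid that leaves the doubly allylic ester and the silyl ether untouched.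

**Step 9**
Reactants: 14 (4S,5R,6R)-2-{[(tert-butyldiphenylsilyl)oxy]methyl}-6-hydroxy-4-[(2-methylpropanoyl)oxy]-5-(prop-1-en-2-yl)cyclohex-2-en-1-one
Product: 15 (4S,5R,6R)-2-{[(tert-butyldiphenylsilyl)oxy]methyl}-6-hydroxy-4-[(2-methylpropanoyl)oxy]-5-(propan-2-yl)cyclohex-2-en-1-one
Conditions: H2 (1 atm), RhCl(PPh3)3 (5 mol%), toluene, rt
Reagents that add atoms: none
Why: Homogeneous hydrogenation with RhCl(PPh3)3 reduces the unhindered 1,1-disubstituted alkene and leaves the trisubstituted conjugated enone and the allylic ester alone, as in the reduction of carvone to carvotanacetone, and no stereocentre is formed.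

**Step 10**
Reactants: 10 [(tert-butyldimethylsilyl)oxy]acetaldehyde, 16 ethyl 2-(triphenyl-λ5-phosphanylidene)propanoate
Product: 17 ethyl (2E)-4-[(tert-butyldimethylsilyl)oxy]-2-methylbut-2-enoate
Conditions: CH2Cl2, rt
Reagents that add atoms: none
Why: Wittig olefination with a stabilised α-methyl ylide gives the trisubstituted enoate with the E geometry of the hydroxytiglate.

**Step 11**
Reactants: 17 ethyl (2E)-4-[(tert-butyldimethylsilyl)oxy]-2-methylbut-2-enoate
Product: 18 (2E)-4-[(tert-butyldimethylsilyl)oxy]-2-methylbut-2-enoic acid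
Conditions: LiOH, THF/H2O, rt; then dilute HCl to pH 4
Reagents that add atoms: lithium hydroxide, [Li+].[OH-]
Why: Saponification of the ethyl ester by addition–elimination at the acyl carbon leaves the primary silyl ether and the alkene geometry unchanged.

**Step 12**
Reactants: 15 (4S,5R,6R)-2-{[(tert-butyldiphenylsilyl)oxy]methyl}-6-hydroxy-4-[(2-methylpropanoyl)oxy]-5-(propan-2-yl)cyclohex-2-en-1-one, 18 (2E)-4-[(tert-butyldimethylsilyl)oxy]-2-methylbut-2-enoic acid
Product: 20 (4S,5S,6R)-6-{[(2E)-4-[(tert-butyldimethylsilyl)oxy]-2-methylbut-2-enoyl]oxy}-2-{[(tert-butyldiphenylsilyl)oxy]methyl}-4-[(2-methylpropanoyl)oxy]-5-(propan-2-yl)cyclohex-2-en-1-one, via mixed anhydride 19 (not isolated)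
Conditions: 18, 2,4,6-Cl3C6H2COCl, Et3N, THF, rt; then 15, DMAP, toluene, rt
Reagents that add atoms: none
Why: Yamaguchi esterification, in which DMAP attacks the mixed anhydride 19 at the less hindered enoyl carbonyl and the acylpyridinium acylates the hindered C6 hydroxyl at oxygen, so C6 keeps its configuration (the C5 descriptor changes from R to S only because acylation of O6 alters the priorities).

**Step 13**
Reactants: 20 (4S,5S,6R)-6-{[(2E)-4-[(tert-butyldimethylsilyl)oxy]-2-methylbut-2-enoyl]oxy}-2-{[(tert-butyldiphenylsilyl)oxy]methyl}-4-[(2-methylpropanoyl)oxy]-5-(propan-2-yl)cyclohex-2-en-1-one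
Product: 21 (4S,5S,6R)-2-(hydroxymethyl)-6-{[(2E)-4-hydroxy-2-methylbut-2-enoyl]oxy}-4-[(2-methylpropanoyl)oxy]-5-(propan-2-yl)cyclohex-2-en-1-one (CNP0254776.1)
Conditions: HF·pyridine, pyridine, THF, 0 °C → rt
Reagents that add atoms: none
Why: Desilylation with buffered HF·pyridine cleaves both primary silyl ethers under non-basic conditions that avoid acyl migration, enolisation at C6 and loss of the C4 ester.

**Compound list**
1 | prop-2-yn-1-ol | C#CCO | starting material
2 | tert-butyl(diphenyl)(prop-2-yn-1-yloxy)silane | C#CCO[Si](c1ccccc1)(c1ccccc1)C(C)(C)C | intermediate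
3 | 3-methylbut-2-enal | CC(C)=CC=O | starting material
4 | methyl{3-[(tert-butyldiphenylsilyl)oxy]prop-1-yn-1-yl}zinc | C[Zn]C#CCO[Si](c1ccccc1)(c1ccccc1)C(C)(C)C | intermediate
5 | (4R)-1-[(tert-butyldiphenylsilyl)oxy]-6-methylhept-5-en-2-yn-4-ol | CC(C)=C[C@@H](O)C#CCO[Si](c1ccccc1)(c1ccccc1)C(C)(C)C | intermediate
6 | sodium (5R)-3-{[(tert-butyldiphenylsilyl)oxy]methyl}-2,2-bis(2-methoxyethoxy)-5-(2-methylprop-1-en-1-yl)-2,5-dihydro-1,2-oxaaluminol-2-uide (cyclic vinylalanate) | CC(C)=C[C@@H]1C=C(CO[Si](c2ccccc2)(c2ccccc2)C(C)(C)C)[Al-](OCCOC)(OCCOC)O1.[Na+] | intermediate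
7 | (2Z,4R)-1-[(tert-butyldiphenylsilyl)oxy]-2-iodo-6-methylhepta-2,5-dien-4-ol | CC(C)=C[C@@H](O)/C=C(\I)CO[Si](c1ccccc1)(c1ccccc1)C(C)(C)C | intermediate
8 | 2-methylpropanoyl chloride | CC(C)C(Cl)=O | starting material
9 | (2Z,4R)-1-[(tert-butyldiphenylsilyl)oxy]-2-iodo-6-methylhepta-2,5-dien-4-yl 2-methylpropanoate | CC(C)=C[C@@H](OC(=O)C(C)C)/C=C(\I)CO[Si](c1ccccc1)(c1ccccc1)C(C)(C)C | intermediate
10 | [(tert-butyldimethylsilyl)oxy]acetaldehyde | O=CCO[Si](C)(C)C(C)(C)C | starting material
11 | (3Z,5R)-1-[(tert-butyldimethylsilyl)oxy]-3-{[(tert-butyldiphenylsilyl)oxy]methyl}-2-hydroxy-7-methylocta-3,6-dien-5-yl 2-methylpropanoate (both C2 epimers) | CC(C)=C[C@@H](OC(=O)C(C)C)/C=C(\C(O)CO[Si](C)(C)C(C)(C)C)CO[Si](c1ccccc1)(c1ccccc1)C(C)(C)C | intermediate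
12 | (3Z,5R)-3-{[(tert-butyldiphenylsilyl)oxy]methyl}-1,2-dihydroxy-7-methylocta-3,6-dien-5-yl 2-methylpropanoate (both C2 epimers) | CC(C)=C[C@@H](OC(=O)C(C)C)/C=C(\C(O)CO)CO[Si](c1ccccc1)(c1ccccc1)C(C)(C)C | intermediate
13 | (3Z,5R)-3-{[(tert-butyldiphenylsilyl)oxy]methyl}-7-methyl-1,2-dioxoocta-3,6-dien-5-yl 2-methylpropanoate | O=CC(=O)/C(CO[Si](c1ccccc1)(c1ccccc1)C(C)(C)C)=C\[C@H](OC(=O)C(C)C)C=C(C)C | intermediate
14 | (4S,5R,6R)-2-{[(tert-butyldiphenylsilyl)oxy]methyl}-6-hydroxy-4-[(2-methylpropanoyl)oxy]-5-(prop-1-en-2-yl)cyclohex-2-en-1-one | O[C@H]1C(=O)C(CO[Si](c2ccccc2)(c2ccccc2)C(C)(C)C)=C[C@H](OC(=O)C(C)C)[C@@H]1C(C)=C | intermediate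
15 | (4S,5R,6R)-2-{[(tert-butyldiphenylsilyl)oxy]methyl}-6-hydroxy-4-[(2-methylpropanoyl)oxy]-5-(propan-2-yl)cyclohex-2-en-1-one | O[C@H]1C(=O)C(CO[Si](c2ccccc2)(c2ccccc2)C(C)(C)C)=C[C@H](OC(=O)C(C)C)[C@@H]1C(C)C | intermediate
16 | ethyl 2-(triphenyl-λ5-phosphanylidene)propanoate | CCOC(=O)C(C)=P(c1ccccc1)(c1ccccc1)c1ccccc1 | starting material
17 | ethyl (2E)-4-[(tert-butyldimethylsilyl)oxy]-2-methylbut-2-enoate | CCOC(=O)/C(C)=C/CO[Si](C)(C)C(C)(C)C | intermediate
18 | (2E)-4-[(tert-butyldimethylsilyl)oxy]-2-methylbut-2-enoic acid | C/C(=C\CO[Si](C)(C)C(C)(C)C)C(=O)O | intermediate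
19 | (2E)-4-[(tert-butyldimethylsilyl)oxy]-2-methylbut-2-enoic 2,4,6-trichlorobenzoic anhydride | C/C(=C\CO[Si](C)(C)C(C)(C)C)C(=O)OC(=O)c1c(Cl)cc(Cl)cc1Cl | intermediate
20 | (4S,5S,6R)-6-{[(2E)-4-[(tert-butyldimethylsilyl)oxy]-2-methylbut-2-enoyl]oxy}-2-{[(tert-butyldiphenylsilyl)oxy]methyl}-4-[(2-methylpropanoyl)oxy]-5-(propan-2-yl)cyclohex-2-en-1-one | C/C(=C\CO[Si](C)(C)C(C)(C)C)C(=O)O[C@H]1C(=O)C(CO[Si](c2ccccc2)(c2ccccc2)C(C)(C)C)=C[C@H](OC(=O)C(C)C)[C@@H]1C(C)C | intermediate
21 | (4S,5S,6R)-2-(hydroxymethyl)-6-{[(2E)-4-hydroxy-2-methylbut-2-enoyl]oxy}-4-[(2-methylpropanoyl)oxy]-5-(propan-2-yl)cyclohex-2-en-1-one | C/C(=C\CO)C(=O)O[C@H]1C(=O)C(CO)=C[C@H](OC(=O)C(C)C)[C@@H]1C(C)C | target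

**Totals**
Total step count: 13. Longest linear sequence: 11 steps (steps 1–9, 12 and 13).

**Steps most likely to fail**

Step 8. The closure may show poor facial selectivity at C5 relative to C4. The pathway with hydrogen instead of acyloxy in the inside position is the one allylic 1,3-strain prefers; it would give the 4,5-trans series if the catalyst cannot overrule it. The Lewis acid may also ionise the doubly allylic ester. The fallback uses the substrate bias instead of opposing it and inverts C4 afterwards. It sets out from 2 and 3: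
- Alkynylation with (R,R)-ProPhenol gives the antipodal carbinol (4S)-1-[(tert-butyldiphenylsilyl)oxy]-6-methylhept-5-en-2-yn-4-ol F1.
- NaAlH2(OCH2CH2OMe)2 then iodine gives the (2Z,4S)-iodo dienol F2.
- NaH and 4-methoxybenzyl chloride (Bu4NI, THF, 0 °C) give the 4-methoxybenzyl ether F3.
- CrCl2/NiCl2 coupling with 10 gives the carbinol F4, PPTS in MeOH the diol F5, and Swern oxidation the ether-protected vinylglyoxal F6.
- Me2AlCl (CH2Cl2, −78 °C) closes the ring with hydrogen inside and the bulky ether oxygen anti, giving the 4,5-trans-5,6-trans hydroxy ketone F7, which has C5 and C6 as in the target and C4 inverted.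
- H2 with RhCl(PPh3)3 gives the isopropyl compound F8, Yamaguchi esterification with 18 the C6 ester F9, and DDQ (CH2Cl2, pH 7 buffer) the free C4 alcohol F10.
- A Mitsunobu reaction with 2-methylpropanoic acid (PPh3, DIAD, toluene, 0 °C) installs the isobutyrate with inversion and returns to the route at 20.

Step 3. The vinylalanate may lose its β-silyloxy group to give an allene, or hydride may be delivered to the wrong alkyne carbon. The fallback sets out from 5: ruthenium-catalysed trans-hydrosilylation ([Cp*Ru(MeCN)3]PF6, Et3SiH, CH2Cl2, 0 °C → rt) places silicon on the alkyne carbon distal to the free hydroxyl and gives the (2Z,4R)-2-(triethylsilyl) dienol F11. Iododesilylation with retention (NIS, (CF3)2CHOH, 0 °C) returns to the route at 7.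

Step 7. The double oxidation may stall at a hydroxy aldehyde that closes to hemiacetals or oligomerises, and the vinylglyoxal may hydrate on handling. The fallback sets out from 11 and makes the ketone before the primary carbinol is unmasked: Dess–Martin periodinane (NaHCO3, CH2Cl2) gives the silyloxy ketone F12; HF·pyridine/pyridine (THF, 0 °C) removes only the primary tert-butyldimethylsilyl group to give the hydroxy ketone F13; a second Dess–Martin oxidation under anhydrous buffered conditions oxidises the ketol carbinol and returns to the route at 13.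

**Further compounds**
F1 | step 8 | (4S)-1-[(tert-butyldiphenylsilyl)oxy]-6-methylhept-5-en-2-yn-4-ol | CC(C)=C[C@H](O)C#CCO[Si](c1ccccc1)(c1ccccc1)C(C)(C)C
F2 | step 8 | (2Z,4S)-1-[(tert-butyldiphenylsilyl)oxy]-2-iodo-6-methylhepta-2,5-dien-4-ol | CC(C)=C[C@H](O)/C=C(\I)CO[Si](c1ccccc1)(c1ccccc1)C(C)(C)C
F3 | step 8 | tert-butyl({(2Z,4S)-2-iodo-4-[(4-methoxybenzyl)oxy]-6-methylhepta-2,5-dien-1-yl}oxy)diphenylsilane | CC(C)=C[C@H](OCc1ccc(OC)cc1)/C=C(\I)CO[Si](c1ccccc1)(c1ccccc1)C(C)(C)C
F4 | step 8 | (3Z,5S)-1-[(tert-butyldimethylsilyl)oxy]-3-{[(tert-butyldiphenylsilyl)oxy]methyl}-5-[(4-methoxybenzyl)oxy]-7-methylocta-3,6-dien-2-ol (both C2 epimers) | CC(C)=C[C@H](OCc1ccc(OC)cc1)/C=C(\C(O)CO[Si](C)(C)C(C)(C)C)CO[Si](c1ccccc1)(c1ccccc1)C(C)(C)C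
F5 | step 8 | (3Z,5S)-3-{[(tert-butyldiphenylsilyl)oxy]methyl}-5-[(4-methoxybenzyl)oxy]-7-methylocta-3,6-diene-1,2-diol (both C2 epimers) | CC(C)=C[C@H](OCc1ccc(OC)cc1)/C=C(\C(O)CO)CO[Si](c1ccccc1)(c1ccccc1)C(C)(C)C
F6 | step 8 | (3Z,5S)-3-{[(tert-butyldiphenylsilyl)oxy]methyl}-5-[(4-methoxybenzyl)oxy]-7-methyl-2-oxoocta-3,6-dienal | O=CC(=O)/C(CO[Si](c1ccccc1)(c1ccccc1)C(C)(C)C)=C\[C@@H](OCc1ccc(OC)cc1)C=C(C)C
F7 | step 8 | (4R,5R,6R)-2-{[(tert-butyldiphenylsilyl)oxy]methyl}-6-hydroxy-4-[(4-methoxybenzyl)oxy]-5-(prop-1-en-2-yl)cyclohex-2-en-1-one | O[C@H]1C(=O)C(CO[Si](c2ccccc2)(c2ccccc2)C(C)(C)C)=C[C@@H](OCc2ccc(OC)cc2)[C@@H]1C(C)=C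
F8 | step 8 | (4R,5R,6R)-2-{[(tert-butyldiphenylsilyl)oxy]methyl}-6-hydroxy-4-[(4-methoxybenzyl)oxy]-5-(propan-2-yl)cyclohex-2-en-1-one | O[C@H]1C(=O)C(CO[Si](c2ccccc2)(c2ccccc2)C(C)(C)C)=C[C@@H](OCc2ccc(OC)cc2)[C@@H]1C(C)C
F9 | step 8 | (4R,5S,6R)-6-{[(2E)-4-[(tert-butyldimethylsilyl)oxy]-2-methylbut-2-enoyl]oxy}-2-{[(tert-butyldiphenylsilyl)oxy]methyl}-4-[(4-methoxybenzyl)oxy]-5-(propan-2-yl)cyclohex-2-en-1-one | C/C(=C\CO[Si](C)(C)C(C)(C)C)C(=O)O[C@H]1C(=O)C(CO[Si](c2ccccc2)(c2ccccc2)C(C)(C)C)=C[C@@H](OCc2ccc(OC)cc2)[C@@H]1C(C)C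
F10 | step 8 | (4R,5S,6R)-6-{[(2E)-4-[(tert-butyldimethylsilyl)oxy]-2-methylbut-2-enoyl]oxy}-2-{[(tert-butyldiphenylsilyl)oxy]methyl}-4-hydroxy-5-(propan-2-yl)cyclohex-2-en-1-one | C/C(=C\CO[Si](C)(C)C(C)(C)C)C(=O)O[C@H]1C(=O)C(CO[Si](c2ccccc2)(c2ccccc2)C(C)(C)C)=C[C@@H](O)[C@@H]1C(C)C
F11 | step 3 | (2Z,4R)-1-[(tert-butyldiphenylsilyl)oxy]-6-methyl-2-(triethylsilyl)hepta-2,5-dien-4-ol | CC(C)=C[C@@H](O)/C=C(\[Si](CC)(CC)CC)CO[Si](c1ccccc1)(c1ccccc1)C(C)(C)C
F12 | step 7 | (3Z,5R)-1-[(tert-butyldimethylsilyl)oxy]-3-{[(tert-butyldiphenylsilyl)oxy]methyl}-7-methyl-2-oxoocta-3,6-dien-5-yl 2-methylpropanoate | CC(C)=C[C@@H](OC(=O)C(C)C)/C=C(\C(=O)CO[Si](C)(C)C(C)(C)C)CO[Si](c1ccccc1)(c1ccccc1)C(C)(C)C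
F13 | step 7 | (3Z,5R)-3-{[(tert-butyldiphenylsilyl)oxy]methyl}-1-hydroxy-7-methyl-2-oxoocta-3,6-dien-5-yl 2-methylpropanoate | CC(C)=C[C@@H](OC(=O)C(C)C)/C=C(\C(=O)CO)CO[Si](c1ccccc1)(c1ccccc1)C(C)(C)C
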